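**Plan**
1. Retrosynthesis: the two S–O bonds are cut first, back to 5,7,4'-tri-O-benzylquercetin with free 3-OH and 3'-OH. Then the C2–C1' bond between ring C and ring B is cut, then O1–C2 and C2–C3 of ring C, back to 2',4',6'-trihydroxyacetophenone.
2. Forward: ring A is bought; ring C is closed onto it as a 2-unsubstituted chromone, and C3 is oxygenated and pivaloylated. Ring B is bought as catechol monobenzyl ether, pivaloylated at O3' and iodinated at C1'.
3. The halves are joined by deprotonative zincation of C2–H and Negishi coupling; depivaloylation, bis-sulfation and hydrogenolysis follow.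
4. Enabling feature: C2–H of the pyranone ring is flanked by O1 and the C3–O ester and is vinylogous to C4=O, so it is by far the most acidic C–H. C1' of ring B is para to O4' and meta to O3', so an acyl group on O3' leaves O4' as sole director.
5. The two pivalates are the helpers: they block and direct at C3 and O3', set O3/O3' apart from the benzylated O5/O7/O4', and leave together to expose exactly the two sulfation sites.
6. Stereochemistry: the target is planar and has no stereocentre, so nothing has to be set; the only stereogenic intermediate (a racemic cis-epoxide) is consumed in the flask.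

Key step: step 7

Remark: the target is drawn as the free bis(hydrogen sulfate); because aryl and enol hydrogen sulfates are acid-labile, the salt is protonated only in the last operation and the acid is kept cold.

**Route**

Step 1
Reactants: 1 2',4',6'-trihydroxyacetophenone
Product: 2 1-[2,4-bis(benzyloxy)-6-hydroxyphenyl]ethan-1-one
Conditions: BnBr (2.1 equiv), K2CO3 (2.2 equiv), DMF, 0 °C → rt
Reagents that add atoms: benzyl bromide, BrCc1ccccc1
Why: Williamson etherification; the 2-OH is hydrogen-bonded to the acetyl C=O and is the least nucleophilic of the three, so two equivalents of benzyl bromide should leave it free for the ring closure.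

Step 2
Reactants: 2 1-[2,4-bis(benzyloxy)-6-hydroxyphenyl]ethan-1-one
Product: 4 5,7-bis(benzyloxy)-4H-chromen-4-one, via enaminone 3 (not isolated)
Conditions: Me2NCH(OMe)2 (3 equiv), toluene, 100 °C; evaporate; AcOH, 80 °C
Reagents that add atoms: N,N-dimethylformamide dimethyl acetal, COC(OC)N(C)C
Why: Condensation of the methyl ketone with the amide acetal gives the β-dimethylaminovinyl ketone, and acid-promoted conjugate addition of the phenol with loss of dimethylamine closes the pyranone ring (enaminone chromone synthesis).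

Step 3
Reactants: 4 5,7-bis(benzyloxy)-4H-chromen-4-one
Product: 6 5,7-bis(benzyloxy)-3-hydroxy-4H-chromen-4-one, via epoxide 5 (not isolated)
Conditions: DMDO (acetone solution, 2.5 equiv), CH2Cl2, 0 °C → rt; evaporate; TsOH·H2O (0.1 equiv), CH2Cl2, rt
Reagents that add atoms: dimethyldioxirane, CC1(C)OO1
Why: Electrophilic dioxirane epoxidation of the enol-ether-like C2=C3 bond, then acid-catalysed opening at the acetal carbon C2 and loss of H3 (epoxide-to-enol isomerisation), is the established passage from chromones and flavones to their 3-hydroxy derivatives; the two epoxide stereocentres (cis by ring constraint, racemic) are erased at once.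

Step 4
Reactants: 6 5,7-bis(benzyloxy)-3-hydroxy-4H-chromen-4-one
Product: 7 5,7-bis(benzyloxy)-4-oxo-4H-chromen-3-yl pivalate
Conditions: PivCl (1.3 equiv), K2CO3 (2 equiv), DMAP (5 mol %), acetone, 0 °C → rt
Reagents that add atoms: pivaloyl chloride, CC(C)(C)C(Cl)=O
Why: O-Acylation of the acidic 3-enol (nucleophilic acyl substitution); the pivalate masks O3, will direct the zinc base to C2 and tolerates organozinc chemistry.

Step 5
Reactants: 8 2-(benzyloxy)phenol
Product: 9 2-(benzyloxy)phenyl pivalate
Conditions: PivCl (1.2 equiv), K2CO3 (2 equiv), DMAP (5 mol %), acetone, rt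
Reagents that add atoms: pivaloyl chloride, CC(C)(C)C(Cl)=O
Why: O-Acylation of the phenol; as an ester, the future O3' loses its donor power, so only the benzyloxy oxygen directs the next step.

Step 6
Reactants: 9 2-(benzyloxy)phenyl pivalate
Product: 10 2-(benzyloxy)-5-iodophenyl pivalate
Conditions: NIS (1.1 equiv), TFA (0.3 equiv), MeCN, rt, dark
Reagents that add atoms: N-iodosuccinimide, O=C1CCC(=O)N1I
Why: Electrophilic aromatic iodination with acid-activated NIS should go para to the benzyloxy group, the only strong donor on the ring, as in the para-halogenation of guaiacol acetate; the ortho site is sterically disfavoured.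

Step 7
Reactants: 7 5,7-bis(benzyloxy)-4-oxo-4H-chromen-3-yl pivalate; 10 2-(benzyloxy)-5-iodophenyl pivalate
Product: 12 5,7-bis(benzyloxy)-2-[4-(benzyloxy)-3-(pivaloyloxy)phenyl]-4-oxo-4H-chromen-3-yl pivalate, via chromonylzinc chloride 11 (not isolated)
Conditions: TMPZnCl·LiCl (1.3 equiv), THF, 0 → 25 °C; then 10 (0.85 equiv), Pd(dba)2 (3 mol %), P(2-furyl)3 (6 mol %), 50 °C
Reagents that add atoms: none
Why: TMPZnCl·LiCl removes the C2 proton, the only hydrogen on ring C, which is acidified by the adjacent ring oxygen O1, by vinylogy to the C4 carbonyl and by the flanking C3 pivaloyloxy group whose carbonyl can pre-coordinate zinc; the resulting 2-chromonylzinc chloride transmetalates to the arylpalladium iodide formed by oxidative addition of Pd(0) into the C–I bond, and reductive elimination forms the C2–C1' bond. The closest known reaction type is the directed zincation of chromones with TMP–zinc amide bases followed by Negishi arylation at C2 to give flavones. No ring is closed and no stereocentre is formed. The step needs C2–H to be taken in preference to the A-ring C6–H and C8–H and the benzylic CH2 groups, which the far higher kinetic acidity of the O1/O3-flanked vinylic C–H and the mildness of the zinc amide should secure, and it needs Ar–I to react in preference to the two pivalate C–O bonds, which palladium does not activate. Zinc, unlike lithium or magnesium, should tolerate both esters and suppress acyl migration to C2 and pyranone ring opening. One event thus delivers the whole flavonol skeleton with its five oxygens already sorted into a benzyl set (O5, O7, O4') and a pivaloyl set (O3, O3').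

Step 8
Reactants: 12 5,7-bis(benzyloxy)-2-[4-(benzyloxy)-3-(pivaloyloxy)phenyl]-4-oxo-4H-chromen-3-yl pivalate
Product: 14 5,7-bis(benzyloxy)-2-[4-(benzyloxy)-3-hydroxyphenyl]-3-hydroxy-4H-chromen-4-one, via disodium salt 13 (not isolated)
Conditions: NaOMe (2.5 equiv), MeOH–THF 1:1, argon, 0 °C → rt; AcOH
Reagents that add atoms: none
Why: Zemplén-type transesterification of the enol and aryl pivalates by methoxide; benzyl ethers are inert, and exclusion of air avoids oxygenation of the flavonolate.

Step 9
Reactants: 14 5,7-bis(benzyloxy)-2-[4-(benzyloxy)-3-hydroxyphenyl]-3-hydroxy-4H-chromen-4-one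
Product: 16 dipotassium 5,7-bis(benzyloxy)-2-[4-(benzyloxy)-3-(sulfonatooxy)phenyl]-4-oxo-4H-chromen-3-yl sulfate, via bis(pyridinium) salt 15 (not isolated)
Conditions: SO3·pyridine (8 equiv), pyridine, 60 °C; then KOH, MeOH, 0 °C, pH 8; Sephadex LH-20
Reagents that add atoms: sulfur trioxide–pyridine complex, O=S(=O)([O-])[n+]1ccccc1; potassium hydroxide, [K+].[OH-]
Why: O-Sulfation by sulfur trioxide transfer at the only two free hydroxyls, O3 and O3'; excess reagent and warming should overcome the hydrogen bond of the 3-OH to C4=O, and potassium exchange gives a salt that does not inhibit the palladium catalyst of the next step.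

Step 10
Reactants: 16 dipotassium 5,7-bis(benzyloxy)-2-[4-(benzyloxy)-3-(sulfonatooxy)phenyl]-4-oxo-4H-chromen-3-yl sulfate
Product: 18 quercetin 3,3'-bissulfate, via dipotassium salt 17 (not isolated)
Conditions: H2 (1 atm), 10% Pd/C, MeOH–THF–H2O, rt; filter; 1.0 M HCl (2.0 equiv), 0 °C; C18 desalting, lyophilisation
Reagents that add atoms: none
Why: Catalytic hydrogenolysis of the three benzyl aryl ethers, a reaction type under which aryl sulfate salts and the flavonol C2=C3 bond persist, followed by stoichiometric protonation of the two sulfate anions in the cold.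

**Compound list**
1 | 2',4',6'-trihydroxyacetophenone | CC(=O)c1c(O)cc(O)cc1O | starting material
2 | 1-[2,4-bis(benzyloxy)-6-hydroxyphenyl]ethan-1-one | CC(=O)c1c(O)cc(OCc2ccccc2)cc1OCc1ccccc1 | intermediate
3 | (E)-1-[2,4-bis(benzyloxy)-6-hydroxyphenyl]-3-(dimethylamino)prop-2-en-1-one | CN(C)/C=C/C(=O)c1c(O)cc(OCc2ccccc2)cc1OCc1ccccc1 | intermediate
4 | 5,7-bis(benzyloxy)-4H-chromen-4-one | O=c1ccoc2cc(OCc3ccccc3)cc(OCc3ccccc3)c12 | intermediate
5 | 5,7-bis(benzyloxy)-2,3-epoxy-2,3-dihydro-4H-chromen-4-one (racemic, cis-fused oxirane; one enantiomer drawn) | O=C1[C@@H]2O[C@@H]2Oc2cc(OCc3ccccc3)cc(OCc3ccccc3)c12 | intermediate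
6 | 5,7-bis(benzyloxy)-3-hydroxy-4H-chromen-4-one | O=c1c(O)coc2cc(OCc3ccccc3)cc(OCc3ccccc3)c12 | intermediate
7 | 5,7-bis(benzyloxy)-4-oxo-4H-chromen-3-yl pivalate | CC(C)(C)C(=O)Oc1coc2cc(OCc3ccccc3)cc(OCc3ccccc3)c2c1=O | intermediate
8 | 2-(benzyloxy)phenol | Oc1ccccc1OCc1ccccc1 | starting material
9 | 2-(benzyloxy)phenyl pivalate | CC(C)(C)C(=O)Oc1ccccc1OCc1ccccc1 | intermediate
10 | 2-(benzyloxy)-5-iodophenyl pivalate | CC(C)(C)C(=O)Oc1cc(I)ccc1OCc1ccccc1 | intermediate
11 | [5,7-bis(benzyloxy)-4-oxo-3-(pivaloyloxy)-4H-chromen-2-yl]zinc chloride (as its LiCl adduct; Zn and Cl from TMPZnCl·LiCl) | CC(C)(C)C(=O)Oc1c([Zn]Cl)oc2cc(OCc3ccccc3)cc(OCc3ccccc3)c2c1=O | intermediate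
12 | 5,7-bis(benzyloxy)-2-[4-(benzyloxy)-3-(pivaloyloxy)phenyl]-4-oxo-4H-chromen-3-yl pivalate | CC(C)(C)C(=O)Oc1cc(-c2oc3cc(OCc4ccccc4)cc(OCc4ccccc4)c3c(=O)c2OC(=O)C(C)(C)C)ccc1OCc1ccccc1 | intermediate
13 | disodium salt (3-olate, 3'-phenolate) of 5,7,4'-tri-O-benzylquercetin | [O-]c1c(-c2ccc(OCc3ccccc3)c([O-])c2)oc2cc(OCc3ccccc3)cc(OCc3ccccc3)c2c1=O.[Na+].[Na+] | intermediate
14 | 5,7-bis(benzyloxy)-2-[4-(benzyloxy)-3-hydroxyphenyl]-3-hydroxy-4H-chromen-4-one (5,7,4'-tri-O-benzylquercetin) | O=c1c(O)c(-c2ccc(OCc3ccccc3)c(O)c2)oc2cc(OCc3ccccc3)cc(OCc3ccccc3)c12 | intermediate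
15 | bis(pyridinium) 5,7,4'-tri-O-benzylquercetin 3,3'-bis(sulfate) | O=c1c(OS(=O)(=O)[O-])c(-c2ccc(OCc3ccccc3)c(OS(=O)(=O)[O-])c2)oc2cc(OCc3ccccc3)cc(OCc3ccccc3)c12.c1cc[nH+]cc1.c1cc[nH+]cc1 | intermediate
16 | dipotassium 5,7-bis(benzyloxy)-2-[4-(benzyloxy)-3-(sulfonatooxy)phenyl]-4-oxo-4H-chromen-3-yl sulfate | O=c1c(OS(=O)(=O)[O-])c(-c2ccc(OCc3ccccc3)c(OS(=O)(=O)[O-])c2)oc2cc(OCc3ccccc3)cc(OCc3ccccc3)c12.[K+].[K+] | intermediate
17 | dipotassium quercetin 3,3'-bis(sulfate) | O=c1c(OS(=O)(=O)[O-])c(-c2ccc(O)c(OS(=O)(=O)[O-])c2)oc2cc(O)cc(O)c12.[K+].[K+] | intermediate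
18 | quercetin 3,3'-bissulfate (achiral) | O=c1c(OS(=O)(=O)O)c(-c2ccc(O)c(OS(=O)(=O)O)c2)oc2cc(O)cc(O)c12 | target

**Count**
Total steps: 10. Longest linear sequence: 8 steps (steps 1–4, then 7–10); steps 5–6 form the second branch.

**Steps most likely to fail**

Step 7. Transmetalation from the hindered, electron-poor chromonylzinc to arylpalladium may be slow, so that protodezincation and homocoupling of the aryl iodide take over. The fallback inverts the polarity of the coupling; it sets out from 7 and 10 and comes back at 12. The zinc reagent 11, made from 7 as in step 7, is quenched with iodine (THF, 0 °C) to give 5,7-bis(benzyloxy)-2-iodo-4-oxo-4H-chromen-3-yl pivalate F1; this quench also checks how complete the deprotonation is. Miyaura borylation of 10 (B2pin2, PdCl2(dppf), KOAc, dioxane, 80 °C) gives 2-(benzyloxy)-5-(4,4,5,5-tetramethyl-1,3,2-dioxaborolan-2-yl)phenyl pivalate F2. Suzuki–Miyaura coupling of the two (Pd(PPh3)4, K3PO4, dioxane–H2O 10:1, 70 °C) should give 12. The vinylogous acyl iodide should add to Pd(0) readily and the electron-rich aryl boronate should transmetalate readily. Partial loss of a pivalate under the basic conditions would be harmless, because step 8 removes both.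

Step 9. Sulfation of the hydrogen-bonded, flanked 3-OH may stay incomplete, and the enol sulfate may be lost by hydrolysis during salt exchange and chromatography. The fallback carries the sulfates as neutral diesters; it sets out from 14 and comes back at 16. Treatment of 14 with 2,2,2-trichloroethyl chlorosulfate (Et3N, DMAP, THF, 0 °C → rt), a more forcing S(VI) electrophile, should give the silica-stable 5,7-bis(benzyloxy)-2-{4-(benzyloxy)-3-[(2,2,2-trichloroethoxy)sulfonyloxy]phenyl}-4-oxo-4H-chromen-3-yl 2,2,2-trichloroethyl sulfate F3. Reductive β-elimination with zinc dust and ammonium formate (MeOH, rt), which leaves benzyl ethers untouched, should give diammonium 5,7,4'-tri-O-benzylquercetin 3,3'-bis(sulfate) F4. Cation exchange with KOH in MeOH then gives 16.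

Step 3. The dioxirane may react unproductively with the 2-unsubstituted chromone: slow epoxidation of the vinylogous ester, competing oxidation at benzylic CH2, and hydration or ring contraction of the epoxide instead of isomerisation. The fallback postpones the C3 oxygenation until after the C–C coupling, where the 2-aryl group stabilises the C2 cation; it sets out from 4 and 10 and comes back at 14. Chromone 4 is zincated with TMPZnCl·LiCl under the conditions that direct zincation of 2,3-unsubstituted chromones to C2, giving [5,7-bis(benzyloxy)-4-oxo-4H-chromen-2-yl]zinc chloride F5. Negishi coupling with 10 (Pd(dba)2, P(2-furyl)3, THF, 50 °C) should give the flavone 2-(benzyloxy)-5-[5,7-bis(benzyloxy)-4-oxo-4H-chromen-2-yl]phenyl pivalate F6. DMDO (CH2Cl2–acetone, 0 °C → rt) gives the racemic flavone epoxide 2-(benzyloxy)-5-[5,7-bis(benzyloxy)-2,3-epoxy-4-oxochroman-2-yl]phenyl pivalate F7. TsOH (cat., CH2Cl2) isomerises it to 2-(benzyloxy)-5-[5,7-bis(benzyloxy)-3-hydroxy-4-oxo-4H-chromen-2-yl]phenyl pivalate F8. Methanolysis as in step 8 (NaOMe, MeOH–THF; AcOH) then gives 14 through its disodium salt 13.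

**Further compounds**
F1 | step 7 | 5,7-bis(benzyloxy)-2-iodo-4-oxo-4H-chromen-3-yl pivalate | CC(C)(C)C(=O)Oc1c(I)oc2cc(OCc3ccccc3)cc(OCc3ccccc3)c2c1=O
F2 | step 7 | 2-(benzyloxy)-5-(4,4,5,5-tetramethyl-1,3,2-dioxaborolan-2-yl)phenyl pivalate | CC(C)(C)C(=O)Oc1cc(B2OC(C)(C)C(C)(C)O2)ccc1OCc1ccccc1
F3 | step 9 | 5,7-bis(benzyloxy)-2-{4-(benzyloxy)-3-[(2,2,2-trichloroethoxy)sulfonyloxy]phenyl}-4-oxo-4H-chromen-3-yl 2,2,2-trichloroethyl sulfate | O=c1c(OS(=O)(=O)OCC(Cl)(Cl)Cl)c(-c2ccc(OCc3ccccc3)c(OS(=O)(=O)OCC(Cl)(Cl)Cl)c2)oc2cc(OCc3ccccc3)cc(OCc3ccccc3)c12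
F4 | step 9 | diammonium 5,7,4'-tri-O-benzylquercetin 3,3'-bis(sulfate) | O=c1c(OS(=O)(=O)[O-])c(-c2ccc(OCc3ccccc3)c(OS(=O)(=O)[O-])c2)oc2cc(OCc3ccccc3)cc(OCc3ccccc3)c12.[NH4+].[NH4+]
F5 | step 3 | [5,7-bis(benzyloxy)-4-oxo-4H-chromen-2-yl]zinc chloride | O=c1cc([Zn]Cl)oc2cc(OCc3ccccc3)cc(OCc3ccccc3)c12
F6 | step 3 | 2-(benzyloxy)-5-[5,7-bis(benzyloxy)-4-oxo-4H-chromen-2-yl]phenyl pivalate | CC(C)(C)C(=O)Oc1cc(-c2cc(=O)c3c(OCc4ccccc4)cc(OCc4ccccc4)cc3o2)ccc1OCc1ccccc1
F7 | step 3 | 2-(benzyloxy)-5-[5,7-bis(benzyloxy)-2,3-epoxy-4-oxochroman-2-yl]phenyl pivalate (racemic, cis-fused oxirane; one enantiomer drawn) | O=C1[C@@H]2O[C@]2(c2ccc(OCc3ccccc3)c(OC(=O)C(C)(C)C)c2)Oc2cc(OCc3ccccc3)cc(OCc3ccccc3)c12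
F8 | step 3 | 2-(benzyloxy)-5-[5,7-bis(benzyloxy)-3-hydroxy-4-oxo-4H-chromen-2-yl]phenyl pivalate | CC(C)(C)C(=O)Oc1cc(-c2oc3cc(OCc4ccccc4)cc(OCc4ccccc4)c3c(=O)c2O)ccc1OCc1ccccc1
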